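**Retrosynthetic overview**
- Pakyonol ⇒ one global hydrogenation/hydrogenolysis of a 20-membered macrocyclic benzil (ArCO–COAr) that still carries a diarylalkyne A–D bridge and a benzyl ether on ring C.
- Key disconnection: the C–C bond between the two carbonyl carbons on rings B and C ⇒ an open-chain dialdehyde. In the forward direction an N-heterocyclic carbene turns one formyl carbon into an acyl anion equivalent (Breslow intermediate) that attacks the other formyl carbon and closes the macrocycle; the resulting pair of ketols is oxidised in the same flask to the single diketone.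
- Dialdehyde ⇒ Sonogashira disconnection at the A–D alkyne ⇒ a bromo diaryl ether (rings A, B) and an ethynyl diaryl ether (rings C, D).
- Each diaryl ether ⇒ SNAr of a phenol on a 4-fluorobenzaldehyde.
- Ring order: the four benzene rings are bought intact; the macrocycle is the only ring formed (step 5), and step 6 removes the alkyne, both carbonyl oxygens and the benzyl group together.

Assumption: the target SMILES has no stereocentre and the 20-membered ring is conformationally mobile, so pakyonol is achiral and no stereocontrol is needed; the carbinol centre of the transient ketols is racemic and is erased in the same flask.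

**Step 1**
Reactants: 1 5-bromo-2-methoxyphenol; 2 4-fluorobenzaldehyde
Product: 3 4-(5-bromo-2-methoxyphenoxy)benzaldehyde
Conditions: K2CO3 (1.5 equiv), DMF, 120 °C, 12 h
Reagents that add atoms: none
Why: SNAr (addition–elimination) in which the phenoxide of 1 displaces the fluoride para to the formyl group of 2, the unactivated aryl bromide staying intact.

**Step 2**
Reactants: 4 4-fluoro-3-hydroxybenzaldehyde
Product: 5 3-(benzyloxy)-4-fluorobenzaldehyde
Conditions: BnBr (1.1 equiv), K2CO3 (1.5 equiv), DMF, rt, 6 h
Reagents that add atoms: benzyl bromide, BrCc1ccccc1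
Why: Williamson ether synthesis at room temperature, where the aryl fluoride is still inert, installing a protecting group that the final hydrogenolysis removes without an extra step.

**Step 3**
Reactants: 5 3-(benzyloxy)-4-fluorobenzaldehyde; 6 3-ethynylphenol
Product: 7 3-(benzyloxy)-4-(3-ethynylphenoxy)benzaldehyde
Conditions: K2CO3 (1.5 equiv), DMF, 110 °C, N2, 12 h
Reagents that add atoms: none
Why: SNAr in which the para formyl group activates the C–F bond of 5 towards the phenoxide of 6, carbonate being too weak to deprotonate or add across the terminal alkyne (end-capping of activated aryl fluorides with 3-ethynylphenol is established practice).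

**Step 4**
Reactants: 3 4-(5-bromo-2-methoxyphenoxy)benzaldehyde; 7 3-(benzyloxy)-4-(3-ethynylphenoxy)benzaldehyde
Product: 8 3-(benzyloxy)-4-[3-({3-(4-formylphenoxy)-4-methoxyphenyl}ethynyl)phenoxy]benzaldehyde
Conditions: PdCl2(PhCN)2 (3 mol%), tri-tert-butylphosphonium tetrafluoroborate (6 mol%), CuI (copper iodide, 2 mol%), diisopropylamine (2 equiv), degassed 1,4-dioxane, rt to 40 °C
Reagents that add atoms: none
Why: Sonogashira coupling in which the electron-rich aryl bromide adds oxidatively to the zerovalent palladium/tri-tert-butylphosphine catalyst and the copper acetylide of 7 transmetalates, conditions that tolerate both formyl groups and the benzyl ether.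

**Step 5**
Reactants: 8 3-(benzyloxy)-4-[3-({3-(4-formylphenoxy)-4-methoxyphenyl}ethynyl)phenoxy]benzaldehyde
Product: 11 alkyne-bridged macrocyclic benzil (B–CO–CO–C 1,2-diketone), via B-keto macrocyclic ketol 9 (not isolated), via C-keto macrocyclic ketol 10 (not isolated)
Conditions: 2-(pentafluorophenyl)-6,7-dihydro-5H-pyrrolo[2,1-c][1,2,4]triazol-2-ium tetrafluoroborate (20 mol%), DBU (20 mol%), degassed THF, 40 °C, 8 added by syringe pump over 12 h to a final 2 mM, then 12 h; AcOH (0.5 equiv) quench; solvent exchange to CH2Cl2 without purification, Dess–Martin periodinane (1.5 equiv), rt, 1 h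
Reagents that add atoms: none
Why: Proposed new method: the triazolylidene adds to one formyl group to give a Breslow intermediate (acyl anion equivalent) that attacks the second, normally electrophilic, formyl carbon in an intramolecular crossed benzoin reaction, and because NHC benzoin formation is reversible, high dilution lets oligomeric adducts revert and funnels material to the nearly strain-free 20-membered ring (a rough geometric estimate gives O···O about 9.6 Å across the rigid m,m'-diarylalkyne with both ether arms on one side, so a bend of about 10° per alkyne carbon brings the two formyl carbons into bonding distance); closure through either formyl group gives the racemic ketols 9 and 10, which, once the carbene is protonated by AcOH so that no retro-benzoin can occur, are oxidised in the same flask by Dess–Martin periodinane to the one achiral 1,2-diketone 11 (the alkyne, benzyl ether and aryl ethers are inert to it), so neither regio- nor stereocontrol is needed; the closest known reactions are NHC-catalysed intramolecular crossed benzoin cyclisations to 5- to 7-membered rings, the cyanide-catalysed cyclooligomerisation of aromatic dialdehydes to macrocyclic cyclobenzoins, and the routine Dess–Martin oxidation of benzoins to benzils.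

**Step 6**
Reactants: 11 alkyne-bridged macrocyclic benzil
Product: 15 pakyonol, via saturated phenolic diketone 12 (not isolated), via B-keto phenolic ketol 13 (not isolated), via C-keto phenolic ketol 14 (not isolated)
Conditions: H2 (1 atm), 10% Pd/C, EtOAc–AcOH (1:1), rt, 3 h; then 70% HClO4 (0.2 equiv), H2 (4 atm), 50 °C, 12 h
Reagents that add atoms: none
Why: Catalytic hydrogenation/hydrogenolysis in which Pd/C first saturates the diarylalkyne and cleaves the aryl benzyl ether to give 12, then reduces the 1,2-diketone through the ketols 13 and 14 and, with HClO4 in AcOH, hydrogenolyses the remaining benzylic C=O and C–OH functions to CH2–CH2 (the classical benzil/benzoin-to-bibenzyl reduction), so everything collapses to achiral 15 while the diaryl ethers and the methyl ether are inert.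

**Compound list**
1 | 5-bromo-2-methoxyphenol | COc1ccc(Br)cc1O | starting material
2 | 4-fluorobenzaldehyde | O=Cc1ccc(F)cc1 | starting material
3 | 4-(5-bromo-2-methoxyphenoxy)benzaldehyde | COc1ccc(Br)cc1Oc1ccc(C=O)cc1 | intermediate
4 | 4-fluoro-3-hydroxybenzaldehyde | O=Cc1ccc(F)c(O)c1 | starting material
5 | 3-(benzyloxy)-4-fluorobenzaldehyde | O=Cc1ccc(F)c(OCc2ccccc2)c1 | intermediate
6 | 3-ethynylphenol | C#Cc1cccc(O)c1 | starting material
7 | 3-(benzyloxy)-4-(3-ethynylphenoxy)benzaldehyde | O=Cc1ccc(Oc2cccc(C#C)c2)c(OCc2ccccc2)c1 | intermediate
8 | 3-(benzyloxy)-4-[3-({3-(4-formylphenoxy)-4-methoxyphenyl}ethynyl)phenoxy]benzaldehyde (open chain B–O–A–C≡C–D–O–C, a formyl group on rings B and C) | COc1ccc(C#Cc2cccc(Oc3ccc(C=O)cc3OCc3ccccc3)c2)cc1Oc1ccc(C=O)cc1 | intermediate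
9 | B-keto macrocyclic ketol: 20-membered ring A–O–B–C(=O)–CH(OH)–C–O–D–C≡C–A, OMe on ring A, OBn on ring C, racemic, not isolated | COc1ccc2cc1Oc1ccc(cc1)C(=O)C(O)c1ccc(c(OCc3ccccc3)c1)Oc1cccc(c1)C#C2 | intermediate
10 | C-keto macrocyclic ketol: 20-membered ring A–O–B–CH(OH)–C(=O)–C–O–D–C≡C–A, OMe on ring A, OBn on ring C, racemic, not isolated | COc1ccc2cc1Oc1ccc(cc1)C(O)C(=O)c1ccc(c(OCc3ccccc3)c1)Oc1cccc(c1)C#C2 | intermediate
11 | alkyne-bridged macrocyclic benzil: 20-membered ring A–O–B–C(=O)–C(=O)–C–O–D–C≡C–A, OMe on ring A, OBn on ring C, achiral | COc1ccc2cc1Oc1ccc(cc1)C(=O)C(=O)c1ccc(c(OCc3ccccc3)c1)Oc1cccc(c1)C#C2 | intermediate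
12 | saturated phenolic diketone: as 11 but A–D bridge CH2CH2 and free OH on ring C, not isolated | COc1ccc2cc1Oc1ccc(cc1)C(=O)C(=O)c1ccc(c(O)c1)Oc1cccc(c1)CC2 | intermediate
13 | B-keto phenolic ketol: as 12 but CH(OH) next to ring C, racemic, not isolated | COc1ccc2cc1Oc1ccc(cc1)C(=O)C(O)c1ccc(c(O)c1)Oc1cccc(c1)CC2 | intermediate
14 | C-keto phenolic ketol: as 12 but CH(OH) next to ring B, racemic, not isolated | COc1ccc2cc1Oc1ccc(cc1)C(O)C(=O)c1ccc(c(O)c1)Oc1cccc(c1)CC2 | intermediate
15 | pakyonol (achiral) | COc1ccc2cc1Oc1ccc(cc1)CCc1ccc(c(O)c1)Oc1cccc(c1)CC2 | target

**Totals**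
Total step count: 6. Longest linear sequence: 5 (steps 2, 3, 4, 5, 6, starting from 4).

**Steps most likely to fail, with fallbacks**

Step 5 (macrocyclic ketol closure and oxidation) is the main risk: oligomerisation may win, or the rigid alkyne may hold the formyl groups apart. It was placed before any saturation of the alkyne because this saves a separate chemoselective hydrogenation. The fallback sets out from 8 and comes back to the route at 15. It replaces the catalytic Breslow pathway by a stoichiometric one-electron coupling. Compound 8 is added slowly to SmI2 (samarium diiodide, 2.5 equiv) in THF at −78 °C to rt at 2 mM. Both aryl aldehydes become ketyl radical anions and couple in an intramolecular pinacol reaction to give the benzyl-protected alkyne-bridged macrocyclic 1,2-diol F1 as a mixture of diastereomers. F1 is then put through the conditions of step 6. It is first saturated and debenzylated to the saturated phenolic macrocyclic triol F2, which loses both benzylic hydroxyl groups by acid-assisted hydrogenolysis to give 15.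

Step 6 (global reduction) may stall at a partly deoxygenated stage or suffer acid-induced side reactions on the catalyst. The fallback sets out from 11 and comes back at 15. It separates the two tasks. Neutral hydrogenation (H2 1 atm, 10% Pd/C, EtOAc, rt, stopped once the alkyne and the benzyl group are consumed) gives 12, which is now isolated. Its two carbonyl groups are then deoxygenated without a metal surface by ionic hydrogenation (Et3SiH 8 equiv, CF3CO2H–CH2Cl2 1:1, 0 °C to 40 °C). The benzylic cations, stabilised by the para aryloxy groups, take hydride from the silane, and 15 results. This fallback makes no compound outside the list (F0).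

Step 3 (SNAr with a phenol that carries a terminal alkyne, on a fluoride partly deactivated by the ortho benzyloxy group) may give alkyne side reactions at the temperature needed. The fallback sets out from 6 and comes back at 8, bypassing 7: couple first, etherify second. Compound 6, with its phenol free, is coupled with bromide 3 under the conditions of step 4 to give 4-{5-[(3-hydroxyphenyl)ethynyl]-2-methoxyphenoxy}benzaldehyde F3. F3 is then arylated with fluoride 5 (K2CO3, DMF, 110 °C), so that only an internal diarylalkyne meets hot carbonate, and 8 is obtained.

**Further compounds**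
F1 | step 5 | benzyl-protected alkyne-bridged macrocyclic 1,2-diol (A–O–B–CH(OH)–CH(OH)–C–O–D–C≡C–A, OBn on ring C; mixture of diastereomers) | COc1ccc2cc1Oc1ccc(cc1)C(O)C(O)c1ccc(c(OCc3ccccc3)c1)Oc1cccc(c1)C#C2
F2 | step 5 | saturated phenolic macrocyclic triol (as F1 but A–D bridge CH2CH2 and free OH on ring C; mixture of diastereomers) | COc1ccc2cc1Oc1ccc(cc1)C(O)C(O)c1ccc(c(O)c1)Oc1cccc(c1)CC2
F0 | step 6 | none | none
F3 | step 3 | 4-{5-[(3-hydroxyphenyl)ethynyl]-2-methoxyphenoxy}benzaldehyde | COc1ccc(C#Cc2cccc(O)c2)cc1Oc1ccc(C=O)cc1
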